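## The problem

CNP0322180.1 is a cis-fused eudesmane; eudesmane numbering is used throughout (ring A = C1–C5 and C10, ring B = C5–C10, C14 on C10, C15 on C4, isopropyl C11–C13 on C7). It carries a C8 ketone, a 7β-isopropyl group, an angular 10β-methyl group and, on the α face of ring A, a secondary angelate at C3 beside a tertiary acetate at C4. There are five stereocentres (C3, C4, C5, C7, C10), two of them fully substituted (C4, C10). They are linked: the cis junction C5/C10 folds ring B under the α face of ring A and so decides from which side a C3=C4 double bond is attacked. Once C4 carries its β-methyl group, the 1,3-related methyl groups C14 and C15 hold the decalin in the one chair–chair form in which a 7β-isopropyl group is equatorial. C7, α to the ketone, can therefore be left to equilibration, whereas C10 and C5 must be set directly and C3/C4 derived from them. The fragile parts are the angelate (Z to E isomerisation to the tiglate under acid, base, nucleophilic catalysts or heat), the cis-vicinal diester (acyl migration between O3 and O4, ionisation of the tertiary acetate) and the epimerisable C7. A short route is possible because of ring A itself. The quaternary methyl carbon C10, flanked by C1 and C5 with the methyl-bearing C4 beyond C5, is the cycloadduct of methacrolein (C1, C10, C14, and C9 as the formyl carbon) with a 3-methyl-1,3-diene (C2–C5, C15). In (E)-β-ocimene that diene already bears on C5 the prenyl chain that holds C6, C7 and C11–C13, and the adduct's C3=C4 double bond is the latent cis-diol.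

## Retrosynthesis

**Acyl–oxygen bonds at O4 and O3.** The tertiary acetate of target 15 is removed first (hydroxy angelate 14), then the angelate, giving cis-diol 11 and angelic acid 12, which is used as its mixed anhydride 13. This order lets reactivity differentiate the hydroxyls: the equatorial secondary C3–OH of 11 is the only one an anhydride reaches without a nucleophilic catalyst, and after that the axial tertiary C4–OH is the only one left. The reverse order would leave a free secondary hydroxyl cis to a tertiary acetate during a slow angeloylation, the arrangement most prone to acyl migration. The forward steps must angeloylate without Z/E isomerisation and acetylate a hindered tertiary alcohol without ionising it.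

**C3–O and C4–O bonds, and the C7 configuration.** Both oxygens of 11 are traced to the C3=C4 double bond of the cis-octalinone 8. Direct osmylation would attack the open, convex β face and give the wrong diol. The Woodward cis-hydroxylation is chosen because it places the oxygens on the face opposite to the first electrophile. Iodonium enters β, acetate opens at C4 from α (iodo acetate 9), and neighbouring-group displacement of iodide from the α side followed by hydrolysis gives hydroxy acetate 10 with both oxygens α and C15 β. C7 is deliberately not corrected in 8. With C4 still trigonal the octalin can flip to a chair form that favours the 7α epimer, whereas in 10 and 11 the conformation is locked and 7β is the equatorial, stable position. One methoxide treatment of 10 therefore removes the acetate and sets C7, giving 11.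

**C7–C8 bond.** Ring B of 8 is opened between the carbonyl carbon and C7, which leads to aldehyde 7. An aldol or Michael closure at C5–C6 or C9–C10 would need extra functional groups. The radical hydroacylation makes the ring, the ketone and the isopropyl group in one redox-neutral isomerisation of the aldehyde and the prenyl alkene. The forward reaction needs 6-exo attack of the C8 acyl radical on C7 and leaves the C3=C4 double bond untouched.

**C8–C9 bond.** Aldehyde 7 is the one-carbon homologue of cycloadduct 3, reached through enol ether 6 from 3 and the ylide 5 of phosphonium salt 4. Building C8 into the dienophile instead would require a β,γ-unsaturated aldehyde, which is no dienophile. Keeping the formyl group on C10 for the cycloaddition and adding C8 afterwards costs two ordinary steps. The hydrolysis of 6 must be mild enough that 7, a citronellal-type enal, does not cyclise.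

**C1–C2 and C5–C10 bonds.** Ring A of 3 is split into methacrolein 1 and (E)-β-ocimene 2. No other cut of ring A produces two commercial components containing all fourteen carbons of 3, with C10 and C5 set in one catalytic step. The forward reaction needs C10-to-C5 ("ortho") regiochemistry, the formyl group endo (cis to the prenyl chain, the relation ring B requires) and one enal face, all from a chiral Lewis acid.

## Roads not taken

**Alternative 1:** Both rings are cut at once (C5–C10 and C6–C7). The forward step is an intramolecular Diels–Alder reaction of the open-chain trienone A1, whose vinyl ketone is tethered through the already oxygenated C3 to a 2-silyloxy diene, giving the cis-fused silyl enol ether A2.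
- Merits: two rings and the C8 oxygen in one step; the C3 oxygen is present from the start; the enol ether gives a regiodefined C8 enolate.
- Weak points: C10 is a diene terminus carrying both the methyl group and the tether, so one of them must sit inside the s-cis diene. This slows the cycloaddition and loosens the endo/exo preference that decides cis or trans fusion. The single stereocentre C3, α to a ketone and epimerisable, must direct the junction through a flexible tether. A2 still lacks the isopropyl group (a poor secondary alkylation at C7, or a multi-step detour) and the C4 methyl carbinol (a face-selective addition next to the junction). A1 itself needs a linear asymmetric synthesis.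
- Comparison: this road is better in ring-forming economy and avoids both the radical step and the silver/iodine chemistry. The chosen plan sets against it that every skeletal carbon, including C14, C15 and the isopropyl group, arrives in two purchased components, and that the route is clearly shorter.

**Alternative 2:** Ring A is closed at C1–C10 while C3–C8 breaks. The forward step is the anionic oxy-Cope rearrangement (KH, 18-crown-6) of the bridged vinyl carbinol A3, obtained by phenol dearomatisation and cycloaddition, giving the cis-octalinone A4.
- Merits: the sigmatropic shift is stereospecific, so the cis junction and the C5/C7/C10 relationship are guaranteed by the geometry of A3; C3 and C4 arrive oxygenated.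
- Weak points: the dearomatisation/cycloaddition entry to A3 is racemic, so the single enantiomer would require a resolution. The C4 ketal must become a methyl carbinol (a methyl nucleophile must choose C4 over C3 and the β face, then C3 must be reduced with the correct sense). The C8=C9 alkene must be turned regioselectively into the C8 ketone.
- Comparison: in certainty of relative configuration at C5, C7 and C10 this road is better than the chosen one, which relies on an endo preference and a later equilibration. The chosen plan sets against it catalyst control of absolute configuration and far fewer oxidation-state corrections.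

**Alternative 3:** Ring A is cut at C3–C4. The forward step is a pinacol cyclisation of keto aldehyde A5 with SmI2 (divalent samarium), giving the cis-diol A6 through a samarium-bridged diolate.
- Merits: the cis-diol appears in one step and by mechanism; the two hydroxyls are already distinguishable; C7 is fixed beforehand; no iodine or silver is needed.
- Weak points: A5 is a cyclohexane with four stereocentres, including the quaternary C10 bearing two different chains, so the main stereochemical problem is only moved into a long preparation of A5. The α,α versus β,β sense of the diol depends on the rotamer of the acetyl group. The C8 oxygen must be carried protected and oxidised late, beside sensitive esters.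
- Comparison: for the diol itself this road is better than the Woodward step. The chosen plan sets against it the formation of ring A and the quaternary centre from commercial materials in a single catalytic step, and roughly half the length.

Key step: step 1

Assumption: the sense of induction of the (S)-oxazaborolidinium catalyst is taken from its formyl C–H···O binding model (Re face at the enal α-carbon open); should it prove opposite, the (R)-catalyst would be used with no other change.

## Route

Step 1
Reactants: 1 methacrolein; 2 (E)-β-ocimene (commercial E/Z mixture, in excess)
Product: 3 (1S,2R)-1,3-dimethyl-2-(3-methylbut-2-en-1-yl)cyclohex-3-ene-1-carbaldehyde (formyl cis to prenyl)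
Conditions: (S)-3,3-diphenyl-1-(2-methylphenyl)tetrahydro-1H,3H-pyrrolo[1,2-c][1,3,2]oxazaborole (20 mol %), Tf2NH (18 mol %), CH2Cl2, −78 to −40 °C
Reagents that add atoms: none
Why: The protonated oxazaborolidine binds the formyl oxygen of 1 at boron, with a formyl C–H···O contact to the ring oxygen, and holds the s-trans enal over one phenyl group so that only the Re face of the α-carbon is open; the E-diene of 2 then adds in a concerted, asynchronous [4+2] cycloaddition in which C1–C2 (enal β-carbon to the unsubstituted diene terminus) runs ahead of C5–C10. The closest known reaction type is the oxazaborolidinium-catalysed enantioselective Diels–Alder reaction of methacrolein with acyclic 1-substituted and 2-substituted butadienes, whose substitution patterns 2 combines. Ring A closes by intermolecular [4+2] cycloaddition through an endo transition state. C10 is controlled by the catalyst (enal face), and C5 follows from the E geometry of the diene together with the endo position of the boron-bound formyl group, which places CHO cis to the prenyl chain. The regiochemistry needed (C10 to C5) should be secured because the first bond joins the two unhindered CH2 termini and leaves allyl-cation character over C3–C5, as with 1-vinylcycloalkene dienes that share the 1,2-dialkyl pattern. Chemoselectivity should be secured because the isolated trisubstituted alkene is no diene and the Z isomer of 2 cannot reach the s-cis conformation, so it stays behind and is removed with the excess diene. Low temperature and slow addition of 2 limit its cationic oligomerisation by the strongly acidic catalyst.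

Step 2
Reactants: 3; 4 (methoxymethyl)triphenylphosphonium chloride
Product: 6 (5S,6R)-5-(2-methoxyethenyl)-1,5-dimethyl-6-(3-methylbut-2-en-1-yl)cyclohex-1-ene (E/Z mixture at the enol ether), via (methoxymethylene)triphenylphosphorane 5 (not isolated)
Conditions: 4, KOt-Bu, THF, 0 °C; then 3, 0 °C to rt
Reagents that add atoms: (methoxymethyl)triphenylphosphonium chloride 4, [Cl-].COC[P+](c1ccccc1)(c1ccccc1)c1ccccc1
Why: Wittig methoxymethylenation; the small, reactive ylide 5 is the standard reagent for homologating neopentyl aldehydes, 3 has no α-hydrogen so nothing can epimerise, and the enol ether geometry is irrelevant.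

Step 3
Reactants: 6
Product: 7 2-[(1R,2S)-1,3-dimethyl-2-(3-methylbut-2-en-1-yl)cyclohex-3-en-1-yl]acetaldehyde
Conditions: 2 M aq HCl, THF, 0 °C to rt; used directly
Reagents that add atoms: water, O
Why: Acid hydrolysis of an enol ether; in the aqueous medium water should capture the oxocarbenium ion faster than the prenyl alkene can, and without a Lewis acid the citronellal-type aldehyde 7 should not undergo carbonyl-ene closure; no stereocentre is touched.

Step 4
Reactants: 7
Product: 8 cis-eudesm-3-en-8-one [(5S,10R); 5β-H, 10β-CH3; both C7 epimers]
Conditions: t-C12H25SH (tert-dodecanethiol, 30 mol %), azobisisobutyronitrile (AIBN, 20 mol %, in portions), degassed PhCl (0.02 M), 80 °C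
Reagents that add atoms: none
Why: Thiol-catalysed radical-chain hydroacylation, the reaction that converts citronellal into menthone: the thiyl radical abstracts the formyl hydrogen, the C8 acyl radical closes 6-exo-trig onto C7 of the prenyl group, and the tertiary C11 radical takes hydrogen back from the thiol. The cis junction is already fixed by C5 and C10; C7 forms without control and is corrected in step 6.

Step 5
Reactants: 8
Product: 10 (3R,4S,5S,10R)-4-acetoxy-3-hydroxy-cis-eudesman-8-one (3α-OH, 4α-OAc, 4β-CH3; both C7 epimers), via 3β-iodo-4α-acetoxy-cis-eudesman-8-one 9 (not isolated)
Conditions: I2 (1.05 equiv), AgOAc (2.2 equiv), AcOH, rt; then H2O, 90 °C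
Reagents that add atoms: silver acetate, [Ag+].CC(=O)[O-]; water, O
Why: Woodward cis-hydroxylation: iodonium adds to the convex β face (ring B lies under the α face), acetate opens it anti at the more substituted C4 to give 9, and silver-assisted displacement of the C3 iodide by the neighbouring acetate from the α side followed by hydrolysis of the cyclic cation in wet acetic acid leaves both oxygens α and C15 β. The axial C4 acetate is the expected ring-opening product, and any O3-acetate isomer converges in step 6.

Step 6
Reactants: 10
Product: 11 (3R,4S,5S,7R,10R)-3,4-dihydroxy-cis-eudesman-8-one (3α,4α-diol, 7β-isopropyl)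
Conditions: NaOMe (0.5 equiv), MeOH, rt to 40 °C
Reagents that add atoms: none
Why: Zemplén transesterification removes the acetate while the same methoxide equilibrates C7 through the C8 enolate; with C14 and C15 both equatorial on ring A the decalin is locked in the chair–chair form in which 7β-isopropyl is equatorial and a 7α group would be syn-axial to C4, so the natural epimer should strongly predominate.

Step 7
Reactants: 11; 12 angelic acid
Product: 14 (3R,4S,5S,7R,10R)-4-hydroxy-8-oxo-cis-eudesman-3-yl (Z)-2-methylbut-2-enoate, via angelic 2,4,6-trichlorobenzoic anhydride 13 (not isolated)
Conditions: 12, 2,4,6-Cl3C6H2COCl, Et3N, toluene, rt; then 11, 75 °C (no DMAP)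
Reagents that add atoms: angelic acid 12, C/C=C(/C)C(=O)O
Why: Yamaguchi esterification; the mixed anhydride 13 should acylate only the equatorial secondary C3–OH, the axial tertiary C4–OH being inert under these conditions, and leaving out the nucleophilic catalyst avoids the addition–elimination pathway that turns angelates into tiglates.

Step 8
Reactants: 14
Product: 15 CNP0322180.1, (3R,4S,5S,7R,10R)-4-acetoxy-8-oxo-cis-eudesman-3-yl (Z)-2-methylbut-2-enoate (3α-angeloyloxy, 4α-acetoxy, 5β-H, 7β-isopropyl, 10β-CH3)
Conditions: Ac2O (10 equiv), Et3N, 4-(dimethylamino)pyridine (DMAP, 1 equiv), CH2Cl2, rt to 40 °C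
Reagents that add atoms: acetic anhydride, CC(=O)OC(C)=O
Why: Steglich-type DMAP-catalysed acetylation of a tertiary alcohol; the only other hydroxyl is already blocked as the angelate, the basic non-ionising conditions cannot open the C4–O bond, and C7 is already in its thermodynamic configuration.

## Compound list

1 | methacrolein (2-methylprop-2-enal) | CC(=C)C=O | starting material
2 | (E)-β-ocimene, (3E)-3,7-dimethylocta-1,3,6-triene | C=C/C(C)=C/CC=C(C)C | starting material
3 | (1S,2R)-1,3-dimethyl-2-(3-methylbut-2-en-1-yl)cyclohex-3-ene-1-carbaldehyde (formyl cis to prenyl) | O=C[C@@]1(C)CCC=C(C)[C@H]1CC=C(C)C | intermediate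
4 | (methoxymethyl)triphenylphosphonium chloride | [Cl-].COC[P+](c1ccccc1)(c1ccccc1)c1ccccc1 | starting material
5 | (methoxymethylene)triphenylphosphorane | COC=P(c1ccccc1)(c1ccccc1)c1ccccc1 | intermediate
6 | (5S,6R)-5-(2-methoxyethenyl)-1,5-dimethyl-6-(3-methylbut-2-en-1-yl)cyclohex-1-ene (E/Z mixture) | COC=C[C@@]1(C)CCC=C(C)[C@H]1CC=C(C)C | intermediate
7 | 2-[(1R,2S)-1,3-dimethyl-2-(3-methylbut-2-en-1-yl)cyclohex-3-en-1-yl]acetaldehyde | O=CC[C@@]1(C)CCC=C(C)[C@H]1CC=C(C)C | intermediate
8 | cis-eudesm-3-en-8-one, (5S,10R), both C7 epimers | CC1=CCC[C@]2(C)CC(=O)C(C(C)C)C[C@H]12 | intermediate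
9 | (3S,4S,5S,10R)-4-acetoxy-3-iodo-cis-eudesman-8-one (3β-I, 4α-OAc; both C7 epimers) | I[C@H]1CC[C@]2(C)CC(=O)C(C(C)C)C[C@@H]2[C@]1(C)OC(C)=O | intermediate
10 | (3R,4S,5S,10R)-4-acetoxy-3-hydroxy-cis-eudesman-8-one (3α-OH, 4α-OAc; both C7 epimers) | O[C@@H]1CC[C@]2(C)CC(=O)C(C(C)C)C[C@@H]2[C@]1(C)OC(C)=O | intermediate
11 | (3R,4S,5S,7R,10R)-3,4-dihydroxy-cis-eudesman-8-one (3α,4α-diol, 7β-isopropyl) | O[C@@H]1CC[C@]2(C)CC(=O)[C@@H](C(C)C)C[C@@H]2[C@]1(C)O | intermediate
12 | angelic acid, (Z)-2-methylbut-2-enoic acid | C/C=C(/C)C(=O)O | starting material
13 | angelic 2,4,6-trichlorobenzoic anhydride | C/C=C(/C)C(=O)OC(=O)c1c(Cl)cc(Cl)cc1Cl | intermediate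
14 | (3R,4S,5S,7R,10R)-4-hydroxy-8-oxo-cis-eudesman-3-yl (Z)-2-methylbut-2-enoate | C/C=C(/C)C(=O)O[C@@H]1CC[C@]2(C)CC(=O)[C@@H](C(C)C)C[C@@H]2[C@]1(C)O | intermediate
15 | CNP0322180.1, (3R,4S,5S,7R,10R)-4-acetoxy-8-oxo-cis-eudesman-3-yl (Z)-2-methylbut-2-enoate | C/C=C(/C)C(=O)O[C@@H]1CC[C@]2(C)CC(=O)[C@@H](C(C)C)C[C@@H]2[C@]1(C)OC(C)=O | target

## Count and risks

Total step count: 8. Longest linear sequence: 8 steps (1 and 2 to 15).

**Step 1 (key step).** Most likely to go wrong: erosion of endo and facial selectivity, because the α-methyl group of 1 competes with the formyl group for the endo position and makes 1 a sluggish dienophile. Partial leakage into the para regiochemical mode and acid-induced oligomerisation of 2 are further risks. The fallback sets out from 2 and returns at 3. Acrolein replaces 1 under the same catalyst; without the α-substituent it reacts faster and its endo preference is uncontested, so the adduct should be (1S,2S)-3-methyl-2-(3-methylbut-2-en-1-yl)cyclohex-3-ene-1-carbaldehyde F1, with formyl cis to prenyl and the same C5 configuration. Its potassium enolate (KOt-Bu, THF, 0 °C) is then C-methylated with MeI. Allylic strain from both flanking trigonal carbons holds the C5 prenyl group pseudo-axial, so the electrophile should enter anti to it, which gives 3. C5 is then set by the cycloaddition and C10 by the alkylation.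

**Step 5.** Most likely to go wrong: loss of control in the iodonium/cyclic-cation sequence, through elimination from the cationic tertiary C4, incomplete β-face selectivity of the iodonium step with the epimer mixture at C7, or α-iodination of the ketone. The fallback sets out from 8 and returns at 11; it keeps the β-face attack but replaces the neighbouring-group inversion by an oxidation/reduction at C3.
- m-Chloroperbenzoic acid with NaHCO3 in CH2Cl2 at 0 °C should give 3β,4β-epoxy-cis-eudesman-8-one F4.
- Dilute HClO4 in aqueous THF opens it trans-diaxially at the tertiary C4 from the α side to cis-eudesmane-3β,4α-diol-8-one F5.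
- Dess–Martin periodinane oxidises the secondary alcohol to 4α-hydroxy-cis-eudesmane-3,8-dione F6.
- NaBH4 (one hydride equivalent, MeOH–CH2Cl2, −78 °C) should reduce the more electrophilic and less hindered α-hydroxy ketone by axial, β-face delivery to 3α,4α-dihydroxy-cis-eudesman-8-one F7 (C7 epimer mixture).
- The methoxide conditions of step 6 then convert F7 into 11.

**Step 4.** Most likely to go wrong: diversion of the acyl radical or the chain carrier. Possible paths are bridging attack on the ring A alkene, reversible thiyl abstraction of the doubly activated C5–H with scrambling of that centre, decarbonylation, or simple chain failure with the electron-rich alkene. The fallback sets out from 7 and returns at 8; it makes the same C7–C8 bond by a closed-shell path.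
- Me2AlCl in CH2Cl2 at −78 °C effects the carbonyl-ene cyclisation (the citronellal-to-isopulegol reaction) to cis-eudesma-3,11-dien-8-ol F2.
- RhCl(PPh3)3 under H2 in benzene hydrogenates only the 1,1-disubstituted alkene, giving cis-eudesm-3-en-8-ol F3.
- Dess–Martin periodinane oxidation gives 8, again as a C7 mixture that step 6 corrects.

**Step 8.** Most likely to go wrong: failure of the axial, doubly flanked tertiary hydroxyl to acetylate before side processes take over, namely migration of the angeloyl group to O4 followed by acetylation at O3, or slow isomerisation of the angelate under prolonged base and heat. The fallback sets out from 11 and returns at 15; it installs the tertiary acetate first, by ring opening instead of acylation.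
- MeC(OMe)3 with pyridinium p-toluenesulfonate in CH2Cl2 converts 11 into the cyclic 3α,4α-(1-methoxyethylidene) orthoacetate F8.
- Aqueous AcOH at rt should open it kinetically to the axial ester, (3R,4S,5S,7R,10R)-4-acetoxy-3-hydroxy-cis-eudesman-8-one F9.
- F9 is angeloylated at once with anhydride 13 as in step 7, at the lowest workable temperature to limit acetyl migration, giving 15.

## Further compounds

F1 | step 1 | (1S,2S)-3-methyl-2-(3-methylbut-2-en-1-yl)cyclohex-3-ene-1-carbaldehyde (formyl cis to prenyl) | O=C[C@H]1CCC=C(C)[C@H]1CC=C(C)C
F2 | step 4 | cis-eudesma-3,11-dien-8-ol, (5S,10R), mixture at C7 and C8 | CC1=CCC[C@]2(C)CC(O)C(C(C)=C)C[C@H]12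
F3 | step 4 | cis-eudesm-3-en-8-ol, (5S,10R), mixture at C7 and C8 | CC1=CCC[C@]2(C)CC(O)C(C(C)C)C[C@H]12
F4 | step 5 | 3β,4β-epoxy-cis-eudesman-8-one, both C7 epimers | O1[C@H]2CC[C@]3(C)CC(=O)C(C(C)C)C[C@@H]3[C@@]12C
F5 | step 5 | 3β,4α-dihydroxy-cis-eudesman-8-one (4β-CH3), both C7 epimers | O[C@H]1CC[C@]2(C)CC(=O)C(C(C)C)C[C@@H]2[C@]1(C)O
F6 | step 5 | 4α-hydroxy-cis-eudesmane-3,8-dione, both C7 epimers | O=C1CC[C@]2(C)CC(=O)C(C(C)C)C[C@@H]2[C@]1(C)O
F7 | step 5 | 3α,4α-dihydroxy-cis-eudesman-8-one, both C7 epimers | O[C@@H]1CC[C@]2(C)CC(=O)C(C(C)C)C[C@@H]2[C@]1(C)O
F8 | step 8 | 3α,4α-(1-methoxyethylidenedioxy)-cis-eudesman-8-one (cyclic orthoacetate of 11, both orthoester epimers) | COC1(C)O[C@@H]2CC[C@]3(C)CC(=O)[C@@H](C(C)C)C[C@@H]3[C@]2(C)O1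
F9 | step 8 | (3R,4S,5S,7R,10R)-4-acetoxy-3-hydroxy-cis-eudesman-8-one (7β-isopropyl) | O[C@@H]1CC[C@]2(C)CC(=O)[C@@H](C(C)C)C[C@@H]2[C@]1(C)OC(C)=O
A1 | alternative 1 | (4R,7E)-9-(tert-butyldimethylsilyloxy)-4-(4-methoxybenzyloxy)-7-methyldeca-1,7,9-trien-3-one | C=CC(=O)[C@H](OCc1ccc(OC)cc1)CC/C(C)=C/C(=C)O[Si](C)(C)C(C)(C)C
A2 | alternative 1 | cis-fused 3-(4-methoxybenzyloxy)-10-methyl-8-(tert-butyldimethylsilyloxy)octal-8-en-4-one (eudesmane numbering) | COc1ccc(CO[C@@H]2CC[C@]3(C)C=C(O[Si](C)(C)C(C)(C)C)CC[C@@H]3C2=O)cc1
A3 | alternative 2 | 2-ethenyl-3,3-dimethoxy-5-methyl-7-(propan-2-yl)bicyclo[2.2.2]oct-5-en-2-ol (vinyl and isopropyl syn to the alkene bridge) | C=C[C@@]1(O)[C@H]2C=C(C)[C@H](C[C@@H]2C(C)C)C1(OC)OC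
A4 | alternative 2 | cis-fused 4,4-dimethoxy-10-methyl-7-isopropyloctal-8-en-3-one (eudesmane numbering) | O=C1CC[C@]2(C)C=C[C@@H](C(C)C)C[C@@H]2C1(OC)OC
A5 | alternative 3 | 3-[2-acetyl-5-(tert-butyldimethylsilyloxy)-1-methyl-4-(propan-2-yl)cyclohexyl]propanal (configuration as in A6) | O=CCC[C@]1(C)C[C@H](O[Si](C)(C)C(C)(C)C)[C@@H](C(C)C)C[C@@H]1C(C)=O
A6 | alternative 3 | cis-eudesmane-3α,4α-diol 8α-tert-butyldimethylsilyl ether | O[C@@H]1CC[C@]2(C)C[C@H](O[Si](C)(C)C(C)(C)C)[C@@H](C(C)C)C[C@@H]2[C@]1(C)O
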